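The cyclopentanone ring (C1–C5) is opened at C1–C2. Quaternary C4 then carries, besides its methyl group, the ring arm C3–C2 and the benzylic branch C7'. Drawing both as vinyl groups (the second with one sacrificial carbon) makes C4 a prochiral divinyl carbon beta to a C1 aldehyde, that is, a 4-pentenal. One rhodium-catalysed hydroacylation with a chiral bisphosphine picks one of the two diastereotopic vinyl groups, forms C1–C2, closes the five-membered ring and creates the C4 stereocentre. The spared vinyl group later becomes C7'. The precursor 16 is a carene-derived 2-cyclopropyl-3-methyl-3-vinylpent-4-enal whose C10 ketone is masked as a dioxolane.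

Key step: step 11

Atom labels: C1 ring C=O; C2 and C3 ring CH2; C4 quaternary ring carbon; C5 ring CH; C6 cyclopropane CH on C5; C7 cyclopropane CH bearing the chain C8–C9–C10(=O)–CH3; C11 the CMe2 carbon; C7' the benzylic carbon. In these labels the target is 4R,5R,6R,7R,7'R, with the cyclopropyl group on C5 cis to the C4 methyl group and trans to the C7' branch.

Assumption: the sense of induction of the bisphosphine on 16 cannot be predicted with confidence, so whichever of the two equally available BINAP enantiomers gives the drawn C4 configuration in a trial run is used.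

Remark: the aldehyde of 3 reacts with a glycol faster than its ketone does, so the aldehyde is consumed first (step 2) and C10 is ketalised afterwards (step 3).

Remark: C5 is alpha to a carbonyl group in 16, 19 and 32. It is set in step 8, purified at alcohol 15 and then kept away from base. In 32 it is the thermodynamically preferred epimer.

Remark: 1,3,5-tris(benzyloxy)benzene is taken as a catalogue compound. Benzyl ethers let step 17 do two jobs, and they avoid a boron halide dealkylation next to the cyclopropane and two enolisable ketones.

Step 1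
Reactants: 1 (+)-2-carene
Product: 3 (1S,3R)-2,2-dimethyl-3-(3-oxobutyl)cyclopropane-1-carbaldehyde (cis), via secondary ozonide 2 (not isolated)
Conditions: O3, CH2Cl2, −78 °C; Me2S, −78 °C → rt
Reagents that add atoms: ozone, [O-][O+]=O
Why: Ozonolysis with reductive work-up (Criegee mechanism) cleaves the only C=C bond of 1 and leaves the cyclopropane alone, so C6 and C7 inherit their cis relationship and absolute configuration from the terpene, and the neutral sulfide reduction spares the epimerisable cis aldehyde.

Step 2
Reactants: 3 cis keto aldehyde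
Product: 4 4-(cis-2,2-dimethyl-3-vinylcyclopropyl)butan-2-one (ring configuration as in 3)
Conditions: MePPh3Br, KN(SiMe3)2, THF, 0 °C; then 3, −78 → 0 °C
Reagents that add atoms: methyltriphenylphosphonium bromide, C[P+](c1ccccc1)(c1ccccc1)c1ccccc1.[Br-]
Why: Wittig methylenation with one equivalent of the unstabilised ylide at low temperature takes the aldehyde well before the methyl ketone, which removes the more reactive carbonyl group before any ketalisation and brings in the carbon that becomes C1, while the poor acidity of a cyclopropane C–H keeps C6 intact.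

Step 3
Reactants: 4 vinylcyclopropyl ketone
Product: 5 2-methyl-2-[2-(cis-2,2-dimethyl-3-vinylcyclopropyl)ethyl]-1,3-dioxolane
Conditions: HOCH2CH2OH, pyridinium p-toluenesulfonate (cat.), benzene, reflux, Dean–Stark
Reagents that add atoms: ethylene glycol, OCCO
Why: Acid-catalysed ketalisation with azeotropic water removal now meets a single carbonyl group (C10), and the weakly acidic pyridinium salt does not ionise the vinylcyclopropane.

Step 4
Reactants: 5 vinylcyclopropane ketal
Product: 7 2-{cis-2,2-dimethyl-3-[2-(2-methyl-1,3-dioxolan-2-yl)ethyl]cyclopropyl}ethanol, via B-alkyl-9-BBN 6 (not isolated)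
Conditions: 9-BBN, THF, 0 °C → rt; then NaOH, H2O2, 0 °C → rt
Reagents that add atoms: hydrogen peroxide, OO
Why: Brown hydroboration–oxidation places boron on the terminal carbon of the monosubstituted alkene for steric reasons, so no cyclopropylcarbinyl borane arises, and alkaline peroxide swaps boron for hydroxyl with ketal and three-membered ring untouched.

Step 5
Reactants: 7 cyclopropylethanol ketal
Product: 8 {cis-2,2-dimethyl-3-[2-(2-methyl-1,3-dioxolan-2-yl)ethyl]cyclopropyl}acetic acid
Conditions: TEMPO (cat.), NaOCl (cat.), NaClO2, MeCN–phosphate buffer (pH 6.7), 35 °C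
Reagents that add atoms: sodium chlorite, [Na+].[O-]Cl=O
Why: TEMPO-catalysed chlorite oxidation takes the primary alcohol through the aldehyde to the acid at nearly neutral pH, where the dioxolane is stable and no stereocentre is at risk.

Step 6
Reactants: 9 (E)-3-methylpent-2-en-4-yn-1-ol
Product: 10 (E)-3-methylpenta-2,4-dien-1-ol
Conditions: H2 (1 atm, one equivalent taken up), Pd/CaCO3 poisoned with Pb(OAc)2, quinoline, Et2O, 0 °C → rt
Reagents that add atoms: none
Why: Lindlar-type semihydrogenation stops at the alkene stage for a terminal alkyne on the poisoned surface and leaves the trisubstituted E alkene alone, and the alkene geometry has no stereochemical consequence later because C4 ends up with two identical vinyl groups.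

Step 7
Reactants: 8 cyclopropylacetic acid ketal; 10 (E)-3-methylpenta-2,4-dien-1-ol
Product: 11 (E)-3-methylpenta-2,4-dienyl ester of 8
Conditions: DCC, DMAP (cat.), CH2Cl2, 0 °C → rt
Reagents that add atoms: none
Why: Steglich esterification joins acid and allylic alcohol under neutral conditions that neither ionise the dienyl alcohol nor touch the ketal.

Step 8
Reactants: 11 dienyl ester
Product: 14 (5R)-2-cyclopropyl-3-methyl-3-vinylpent-4-enoic acid (C10 dioxolane; cyclopropane as in 3), via silyl ketene acetal 12 (not isolated), via trimethylsilyl ester 13 (not isolated)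
Conditions: LiN(iPr)2, THF, −78 °C; Me3SiCl, −78 → 50 °C; then H2O
Reagents that add atoms: none
Why: Ireland–Claisen rearrangement: kinetic enolisation and O-silylation give 12, whose chair-like [3,3] shift forms the crowded C5–C4 bond below 60 °C and turns the dienyl terminus into a non-stereogenic carbon with two identical vinyl groups, while C5 is set by substrate control, since in the A(1,3)-minimised bisected conformer (C6–H eclipsing the ketene acetal) the allyl terminus should come in past the C11 methyl group rather than past the C8–C10 side chain on C7, a moderate preference for the drawn epimer.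

Step 9
Reactants: 14 divinyl acid
Product: 15 (5R)-2-cyclopropyl-3-methyl-3-vinylpent-4-en-1-ol (C10 dioxolane)
Conditions: LiAlH4, THF, 0 °C → reflux; then H2O
Reagents that add atoms: none
Why: Hydride reduction of the hindered acid with LiAlH4 leaves isolated alkenes, ketal and cyclopropane alone, cannot epimerise C5 once the carboxylate is formed, and gives an alcohol from which any minor C5 epimer is removed by chromatography.

Step 10
Reactants: 15 divinyl alcohol
Product: 16 (5R)-2-cyclopropyl-3-methyl-3-vinylpent-4-enal (C10 dioxolane)
Conditions: Dess–Martin periodinane, CH2Cl2, 0 °C → rt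
Reagents that add atoms: none
Why: Dess–Martin oxidation works without base at or below room temperature, so the alpha-branched aldehyde is obtained without over-oxidation and without epimerisation at C5.

Step 11
Reactants: 16 divinyl aldehyde
Product: 19 (4R,5R)-2-cyclopropyl-3-methyl-3-vinylcyclopentanone (C10 dioxolane; cyclopropyl cis to the C4 methyl group), via acylrhodium hydride 17 (not isolated), via acyl rhodacycle 18 (not isolated)
Conditions: [Rh(cod)2]BF4 (5 mol %), BINAP (5.5 mol %, enantiomer giving the (4R) product), CH2Cl2, H2 (1 atm, 30 min, strips cod), Ar purge; then 16, 25 → 40 °C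
Reagents that add atoms: none
Why: Oxidative addition of the C1–H bond to the cationic monovalent rhodium centre gives the trivalent acylrhodium hydride 17, one vinyl group binds and inserts into Rh–H with hydride going to the internal carbon C3 to give the six-membered acyl rhodacycle 18, and C1–C2 reductive elimination releases 19 and the catalyst. The closest known reaction type is the enantioselective intramolecular hydroacylation of 4-pentenals in its desymmetrising form on 3,3-dialkenyl substrates, used here as a selection between diastereotopic groups. The ring C1–C5 closes with both alkene carbons inside it (formally 5-endo), which is possible because the bond is made by reductive elimination from a six-membered metallacycle and not by direct attack. C4 becomes stereogenic only in this step; methyl and vinyl are nearly equal in size, so C5, C6 and C7 should exert little bias and the chiral pocket of the C2-symmetric bisphosphine decides which vinyl group reaches the hydride, while C5 is not touched under these neutral conditions. The step needs cyclisation over decarbonylation, bond formation at the terminal alkene carbon and no alkene migration, and the substrate secures these through the fully substituted C4 (angle compression, no allylic hydrogen), the strain of the alternative cyclobutanone path, the insulation of the cyclopropane from rhodium by C5 and the poor donor ability of the dioxolane.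

Step 12
Reactants: 19 vinyl cyclopentanone
Product: 20 bis(ethylene ketal) of 19 (C1 and C10 both as dioxolanes; C4 and C5 as in 19)
Conditions: Me3SiOCH2CH2OSiMe3, Me3SiOTf (cat.), CH2Cl2, −78 → −20 °C; pyridine quench
Reagents that add atoms: 1,2-bis(trimethylsiloxy)ethane, C[Si](C)(C)OCCO[Si](C)(C)C
Why: Noyori ketalisation (silylated glycol, catalytic silyl triflate) is driven by formation of the disiloxane and works at low temperature on hindered cyclopentanones, which masks C1 against the aryllithium while keeping enol ether formation and thus C5 epimerisation slow.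

Step 13
Reactants: 20 vinyl bis-ketal
Product: 22 C7' aldehyde (formyl group on C4 in place of vinyl; bis-ketal; C4 and C5 spatially as in 19), via terminal ozonide 21 (not isolated)
Conditions: O3, CH2Cl2, −78 °C (Sudan red end point); Me2S, −78 °C → rt
Reagents that add atoms: ozone, [O-][O+]=O
Why: Ozonolysis with reductive work-up cleaves the only alkene left, ketals without an acetal C–H and the cyclopropane being inert at −78 °C, and the resulting neopentyl aldehyde has no alpha hydrogen, so C4 is safe.

Step 14
Reactants: 23 1,3,5-tris(benzyloxy)benzene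
Product: 24 2-bromo-1,3,5-tris(benzyloxy)benzene
Conditions: NBS (1 equiv), CH2Cl2, −78 → 0 °C
Reagents that add atoms: N-bromosuccinimide, O=C1CCC(=O)N1Br
Why: Electrophilic aromatic bromination of the very electron-rich ring with one equivalent of NBS at low temperature stops at the monobromide, all three free positions being equivalent.

Step 15
Reactants: 24 aryl bromide; 22 C7' aldehyde
Product: 26 C7' carbinol [2,4,6-tris(benzyloxy)phenyl](C4)methanol (bis-ketal; both C7' epimers), via aryllithium 25 (not isolated)
Conditions: n-BuLi, THF, −78 °C; then 22, −78 → −30 °C; H2O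
Reagents that add atoms: none
Why: Bromine–lithium exchange followed by 1,2-addition of the aryllithium to a non-enolisable aldehyde is reliable even for neopentyl aldehydes, both ketones are masked, and the C7' carbinol epimers need not be separated because this centre is planarised in the next step.

Step 16
Reactants: 26 C7' carbinol; 27 methallyltrimethylsilane
Product: 29 (7'R)-methallyl adduct (C7' bears H; 2-methylallyl; 2,4,6-tris(benzyloxy)phenyl; bis-ketal), via benzylic cation 28 (not isolated)
Conditions: BF3·OEt2, CH2Cl2, −78 °C; aq NaHCO3
Reagents that add atoms: none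
Why: Hosomi–Sakurai-type SN1 allylation: the three alkoxy groups let the carbinol ionise at −78 °C, well below the threshold for opening of the dioxolanes or for a 1,2-shift from C4, and C7' is set by a Felkin–Anh-like approach to the planar cation 28 in which the C4 methyl group lies next to the ortho benzyloxy group (least A(1,3) strain), the bulky C5 arm stands perpendicular and the silane attacks the opposite face, which corresponds to the drawn configuration.

Step 17
Reactants: 29 methallyl adduct
Product: 30 (7'R)-isobutyl phloroglucinol bis-ketal (2-substituted benzene-1,3,5-triol)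
Conditions: H2 (1 atm), Pd/C, EtOAc–EtOH, rt
Reagents that add atoms: none
Why: Heterogeneous hydrogenation saturates the 1,1-disubstituted alkene and hydrogenolyses the three benzyl ethers in one operation under neutral conditions, whereas the trialkyl cyclopropane, the ketals and the C7'–aryl bond are not cleaved at one atmosphere.

Step 18
Reactants: 30 phloroglucinol bis-ketal
Product: 32 target CNP0217082.3, via bis(iminium) salt 31 (not isolated)
Conditions: [Me2N=CHCl]Cl (2.5 equiv), MeCN, 0 °C → rt; then 1 M HCl, THF–H2O, 40 °C
Reagents that add atoms: (chloromethylene)dimethyliminium chloride, C[N+](C)=CCl.[Cl-]; water, O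
Why: Vilsmeier–Haack formylation attacks the two remaining, extremely nucleophilic ring positions of the free phloroglucinol much faster than any ketal-derived enol ether, and the acidic aqueous stage hydrolyses both iminium groups and both dioxolanes, C5 being safe because a cyclopropyl group trans to the bulky C7' branch is the thermodynamically preferred arrangement next to the C1 ketone.

Compound list
1 | (+)-2-carene, (1S,6R)-3,7,7-trimethylbicyclo[4.1.0]hept-2-ene | CC1=C[C@H]2[C@@H](CC1)C2(C)C | starting material
2 | secondary ozonide (1,2,4-trioxolane) of 1 | CC12CC[C@@H]3[C@H](C(O1)OO2)C3(C)C | intermediate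
3 | (1S,3R)-2,2-dimethyl-3-(3-oxobutyl)cyclopropane-1-carbaldehyde (cis) | CC(=O)CC[C@@H]1[C@H](C=O)C1(C)C | intermediate
4 | 4-(cis-2,2-dimethyl-3-vinylcyclopropyl)butan-2-one | CC(=O)CC[C@@H]1[C@H](C=C)C1(C)C | intermediate
5 | ethylene ketal of 4 | CC1(CC[C@@H]2[C@H](C=C)C2(C)C)OCCO1 | intermediate
6 | B-alkyl-9-borabicyclo[3.3.1]nonane from 5 | CC1(CC[C@@H]2[C@H](CCB3C4CCCC3CCC4)C2(C)C)OCCO1 | intermediate
7 | 2-cyclopropylethanol ketal | CC1(CC[C@@H]2[C@H](CCO)C2(C)C)OCCO1 | intermediate
8 | cyclopropylacetic acid ketal | CC1(CC[C@@H]2[C@H](CC(=O)O)C2(C)C)OCCO1 | intermediate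
9 | (E)-3-methylpent-2-en-4-yn-1-ol | C#C/C(C)=C/CO | starting material
10 | (E)-3-methylpenta-2,4-dien-1-ol | C=C/C(C)=C/CO | intermediate
11 | (E)-3-methylpenta-2,4-dienyl ester of 8 | CC1(CC[C@@H]2[C@H](CC(=O)OC/C=C(C)/C=C)C2(C)C)OCCO1 | intermediate
12 | trimethylsilyl ketene acetal of 11 (ketene acetal geometry without consequence) | CC1(CC[C@@H]2[C@H](C=C(O[Si](C)(C)C)OC/C=C(C)/C=C)C2(C)C)OCCO1 | intermediate
13 | trimethylsilyl ester of 14 | CC1(CC[C@@H]2[C@H]([C@@H](C(=O)O[Si](C)(C)C)C(C)(C=C)C=C)C2(C)C)OCCO1 | intermediate
14 | (5R)-2-cyclopropyl-3-methyl-3-vinylpent-4-enoic acid, C10 dioxolane | CC1(CC[C@@H]2[C@H]([C@@H](C(=O)O)C(C)(C=C)C=C)C2(C)C)OCCO1 | intermediate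
15 | (5R)-2-cyclopropyl-3-methyl-3-vinylpent-4-en-1-ol, C10 dioxolane | CC1(CC[C@@H]2[C@H]([C@@H](CO)C(C)(C=C)C=C)C2(C)C)OCCO1 | intermediate
16 | (5R)-2-cyclopropyl-3-methyl-3-vinylpent-4-enal, C10 dioxolane (key-step precursor) | CC1(CC[C@@H]2[C@H]([C@@H](C=O)C(C)(C=C)C=C)C2(C)C)OCCO1 | intermediate
17 | acylrhodium hydride from 16 (bisphosphine and charge omitted) | CC1(CC[C@@H]2[C@H]([C@@H](C(=O)[RhH])C(C)(C=C)C=C)C2(C)C)OCCO1 | intermediate
18 | six-membered acyl rhodacycle (bisphosphine and charge omitted) | CC1(CC[C@@H]2[C@H]([C@H]3C(=O)[Rh]CC[C@]3(C)C=C)C2(C)C)OCCO1 | intermediate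
19 | (4R,5R)-2-cyclopropyl-3-methyl-3-vinylcyclopentanone, C10 dioxolane (key-step product) | CC1(CC[C@@H]2[C@H]([C@H]3C(=O)CC[C@]3(C)C=C)C2(C)C)OCCO1 | intermediate
20 | C1,C10-bis(ethylene ketal) of 19 | CC1(CC[C@@H]2[C@H]([C@H]3C4(OCCO4)CC[C@]3(C)C=C)C2(C)C)OCCO1 | intermediate
21 | terminal ozonide of 20 | CC1(CC[C@@H]2[C@H]([C@H]3C4(OCCO4)CC[C@]3(C)C3OCOO3)C2(C)C)OCCO1 | intermediate
22 | C7' aldehyde, bis-ketal | CC1(CC[C@@H]2[C@H]([C@H]3C4(OCCO4)CC[C@]3(C)C=O)C2(C)C)OCCO1 | intermediate
23 | 1,3,5-tris(benzyloxy)benzene | c1ccccc1COc1cc(OCc2ccccc2)cc(OCc2ccccc2)c1 | starting material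
24 | 2-bromo-1,3,5-tris(benzyloxy)benzene | Brc1c(OCc2ccccc2)cc(OCc2ccccc2)cc1OCc1ccccc1 | intermediate
25 | 2,4,6-tris(benzyloxy)phenyllithium | [Li]c1c(OCc2ccccc2)cc(OCc2ccccc2)cc1OCc1ccccc1 | intermediate
26 | C7' carbinol, bis-ketal (both C7' epimers) | CC1(CC[C@@H]2[C@H]([C@H]3C4(OCCO4)CC[C@]3(C)C(O)c3c(OCc4ccccc4)cc(OCc4ccccc4)cc3OCc3ccccc3)C2(C)C)OCCO1 | intermediate
27 | methallyltrimethylsilane | CC(=C)C[Si](C)(C)C | starting material
28 | 2,4,6-tris(benzyloxy)benzylic cation at C7' | CC1(CC[C@@H]2[C@H]([C@H]3C4(OCCO4)CC[C@]3(C)[CH+]c3c(OCc4ccccc4)cc(OCc4ccccc4)cc3OCc3ccccc3)C2(C)C)OCCO1 | intermediate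
29 | (7'R)-methallyl adduct, tribenzyl ether, bis-ketal | CC1(CC[C@@H]2[C@H]([C@H]3C4(OCCO4)CC[C@]3(C)[C@@H](CC(C)=C)c3c(OCc4ccccc4)cc(OCc4ccccc4)cc3OCc3ccccc3)C2(C)C)OCCO1 | intermediate
30 | (7'R)-isobutyl phloroglucinol, bis-ketal | CC1(CC[C@@H]2[C@H]([C@H]3C4(OCCO4)CC[C@]3(C)[C@@H](CC(C)C)c3c(O)cc(O)cc3O)C2(C)C)OCCO1 | intermediate
31 | 3',5'-bis(dimethyliminiomethyl) dichloride of 30 | CC1(CC[C@@H]2[C@H]([C@H]3C4(OCCO4)CC[C@]3(C)[C@@H](CC(C)C)c3c(O)c(C=[N+](C)C)c(O)c(C=[N+](C)C)c3O)C2(C)C)OCCO1.[Cl-].[Cl-] | intermediate
32 | CNP0217082.3 (4R,5R,6R,7R,7'R) | CC(=O)CC[C@@H]1[C@H]([C@H]2C(=O)CC[C@]2(C)[C@@H](CC(C)C)c2c(O)c(C=O)c(O)c(C=O)c2O)C1(C)C | target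

Total step count: 18. Longest linear sequence: 16 steps (steps 1–5, 7–13 and 15–18, from 1 to 32). Steps 6 and 14 are one-step side branches.

Steps most likely to fail

Step 11. The catalyst may discriminate poorly between the two vinyl groups. Decarbonylation of the acylrhodium hydride may also outrun alkene insertion and deactivate the rhodium. The fallback replaces C–H activation by ring-closing metathesis and runs from 16 back to 19. Vinylmagnesium bromide is added to 16 to give the triene carbinol F1. The second-generation Grubbs catalyst (or a chiral molybdenum alkylidene if reagent control is wanted) then closes the only ring that can form. This gives the cyclopentenol F2, whose C4 diastereomers are separated by chromatography. Dess–Martin oxidation gives the enone F3. Conjugate reduction with [(Ph3P)CuH]6 leaves the vinyl group alone and delivers 19.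

Step 16. Capture of the cation may show poor or reversed facial selectivity, or the Lewis acid may start to open the dioxolanes. The fallback delivers hydride last instead of carbon last and runs from 26 back to 29. Dess–Martin oxidation of 26 gives the aryl ketone F4. Methallylmagnesium chloride, which adds through a cyclic transition state even to very hindered ketones, gives the tertiary carbinol F5. Ionic reduction with Et3SiH and BF3·OEt2 at −78 °C sends hydride to the same open face of the now tertiary cation. A facial preference that is wrong in step 16 therefore becomes the right one and leads to 29.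

Step 8. Weak discrimination between the two faces of the ketene acetal would erode the configuration at C5. The fallback replaces kinetic control by separation and base equilibration and runs from 14 back to 16.
- The acid 14 is taken on together with the C5-epimeric acid F6.
- Reduction as in step 9 gives 15 and the C5-epimeric alcohol F7, which are separated on silica.
- F7 is oxidised with Dess–Martin periodinane to the C5-epimeric aldehyde F8.
- F8 is equilibrated with catalytic DBU in toluene through its enolate.
- The resulting mixture of 16 and F8 is separated. If that is impractical, it is reduced with NaBH4 and separated as 15 and F7.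
- Repeated cycles feed the material into 16.

Further compounds
F1 | step 11 | triene carbinol, 4-cyclopropyl-5-methyl-5-vinylhepta-1,6-dien-3-ol (C10 dioxolane, both C1 epimers) | CC1(CC[C@@H]2[C@H]([C@@H](C(O)C=C)C(C)(C=C)C=C)C2(C)C)OCCO1
F2 | step 11 | cyclopentenol, 5-cyclopropyl-4-methyl-4-vinylcyclopent-2-en-1-ol (C10 dioxolane, C4 and C5 as in 19) | CC1(CC[C@@H]2[C@H]([C@H]3C(O)C=C[C@]3(C)C=C)C2(C)C)OCCO1
F3 | step 11 | enone, 5-cyclopropyl-4-methyl-4-vinylcyclopent-2-en-1-one (C10 dioxolane, C4 and C5 as in 19) | CC1(CC[C@@H]2[C@H]([C@H]3C(=O)C=C[C@]3(C)C=C)C2(C)C)OCCO1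
F4 | step 16 | aryl ketone at C7', tribenzyl ether, bis-ketal | CC1(CC[C@@H]2[C@H]([C@H]3C4(OCCO4)CC[C@]3(C)C(=O)c3c(OCc4ccccc4)cc(OCc4ccccc4)cc3OCc3ccccc3)C2(C)C)OCCO1
F5 | step 16 | tertiary carbinol at C7' bearing methallyl and aryl, bis-ketal | CC1(CC[C@@H]2[C@H]([C@H]3C4(OCCO4)CC[C@]3(C)C(O)(CC(C)=C)c3c(OCc4ccccc4)cc(OCc4ccccc4)cc3OCc3ccccc3)C2(C)C)OCCO1
F6 | step 8 | C5-epimeric acid (5S epimer of 14) | CC1(CC[C@@H]2[C@H]([C@H](C(=O)O)C(C)(C=C)C=C)C2(C)C)OCCO1
F7 | step 8 | C5-epimeric alcohol (5S epimer of 15) | CC1(CC[C@@H]2[C@H]([C@H](CO)C(C)(C=C)C=C)C2(C)C)OCCO1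
F8 | step 8 | C5-epimeric aldehyde (5S epimer of 16) | CC1(CC[C@@H]2[C@H]([C@H](C=O)C(C)(C=C)C=C)C2(C)C)OCCO1
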